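## Retrosynthetic overview
1. The butenolide C3=C4 bond comes from dehydration of a β-hydroxy-γ-lactone. That lactone comes from an intermolecular lithium-enolate aldol between methyl (7-methoxyflavon-8-yl)acetate 15 and 2-(TBSO)-2-methylpropanal 19, which is the key C–C bond.
2. Arylacetate 15 comes from oxidative cleavage of an 8-allyl group, placed at C-8 by aromatic Claisen rearrangement of 7-allyloxyflavone 8.
3. Flavone 8 comes from cyclodehydration of 1,3-diketone 6, made by crossed Claisen condensation of 4-allyloxy-2-hydroxyacetophenone 3 with benzoyl chloride 4.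
4. Aldehyde 19 comes from methyl 2-hydroxyisobutyrate 16 by silylation and partial reduction.
5. Ring order: both benzene rings are bought, the pyranone (ring C) is closed first, and the butenolide is closed last.

Assumption: the target SMILES has no stereocentre, so the molecule is achiral and no enantiocontrol is needed. The transient stereocentres are carried as racemic or diastereomeric mixtures and are erased in step 13.

## Route

Step 1
Reactants: 1 2,4-dihydroxyacetophenone; 2 allyl bromide
Product: 3 1-[4-(allyloxy)-2-hydroxyphenyl]ethanone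
Conditions: K2CO3 (1.2 equiv), acetone, reflux, 8 h
Reagents that add atoms: none
Why: Williamson ether synthesis in which the 2-OH is tied up in a hydrogen bond to the acetyl C=O, so one equivalent of the allylic bromide alkylates only the free, more acidic 4-OH.

Step 2
Reactants: 3 1-[4-(allyloxy)-2-hydroxyphenyl]ethanone; 4 benzoyl chloride
Product: 6 1-[4-(allyloxy)-2-hydroxyphenyl]-3-phenylpropane-1,3-dione, via dilithium phenoxide-enolate 5 (not isolated)
Conditions: LiN(SiMe3)2 (3.2 equiv), THF, −78 to −10 °C, 2 h; then 4 (1.0 equiv), −78 °C to rt, 4 h; 1 M HCl quench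
Reagents that add atoms: none
Why: Crossed Claisen condensation in which dianion 5 is acylated at its enolate carbon by the non-enolisable acid chloride, the third equivalent of base stores the acidic diketone as its salt against double acylation, and any O-benzoate formed converges on 6 by Baker-Venkataraman acyl shift.

Step 3
Reactants: 6 1-[4-(allyloxy)-2-hydroxyphenyl]-3-phenylpropane-1,3-dione
Product: 8 7-(allyloxy)-2-phenyl-4H-chromen-4-one (7-allyloxyflavone), via cyclic hemiketal 7 (not isolated)
Conditions: AcOH, H2SO4 (cat., 0.5 vol%), 95 °C, 1 h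
Reagents that add atoms: none
Why: Acid-catalysed cyclodehydration in which the phenol adds to the benzoyl C=O to give hemiketal 7, water is lost to give the stable 4-pyranone, and the primary allyl aryl ether is not ionised by catalytic acid in this short time.

Step 4
Reactants: 8 7-(allyloxy)-2-phenyl-4H-chromen-4-one
Product: 10 8-allyl-7-hydroxy-2-phenyl-4H-chromen-4-one, via ortho-dienone 9 (not isolated)
Conditions: N,N-diethylaniline, N2, reflux (ca. 215 °C), 5 h
Reagents that add atoms: none
Why: Aromatic Claisen rearrangement ([3,3]-sigmatropic shift) that goes to C-8 rather than C-6 because the C7–C8 bond of the chromone has the higher double-bond character, after which dienone 9 tautomerises to the phenol.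

Step 5
Reactants: 10 8-allyl-7-hydroxy-2-phenyl-4H-chromen-4-one
Product: 11 8-allyl-7-methoxy-2-phenyl-4H-chromen-4-one
Conditions: MeI (1.5 equiv), K2CO3 (2 equiv), DMF, rt, 6 h
Reagents that add atoms: iodomethane, CI
Why: Williamson O-methylation of the only acidic site, a vinylogous-acid phenol, under conditions that touch neither the allyl group nor the pyranone.

Step 6
Reactants: 11 8-allyl-7-methoxy-2-phenyl-4H-chromen-4-one
Product: 13 (7-methoxy-4-oxo-2-phenyl-4H-chromen-8-yl)acetaldehyde, via vicinal diol 12 (not isolated)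
Conditions: OsO4 (2 mol%), NaIO4 (4 equiv), 2,6-lutidine (2 equiv), 1,4-dioxane/H2O 3:1, rt, 3 h
Reagents that add atoms: osmium tetroxide OsO4, O=[Os](=O)(=O)=O; sodium periodate NaIO4 (terminal oxygen source), [Na+].[O-]I(=O)(=O)=O
Why: Lemieux-Johnson oxidation in which OsO4 dihydroxylates the electron-rich terminal alkene much faster than the electron-poor C2=C3 bond of the pyranone, periodate cleaves diol 12, and lutidine suppresses over-oxidation.

Step 7
Reactants: 13 (7-methoxy-4-oxo-2-phenyl-4H-chromen-8-yl)acetaldehyde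
Product: 14 (7-methoxy-4-oxo-2-phenyl-4H-chromen-8-yl)acetic acid
Conditions: NaClO2 (3 equiv), NaH2PO4 (3 equiv), 2-methyl-2-butene (10 equiv), t-BuOH/THF/H2O, 0 °C to rt, 2 h (crude 13 used at once)
Reagents that add atoms: sodium chlorite NaClO2, [Na+].[O-]Cl=O
Why: Pinnick oxidation converts the labile arylacetaldehyde to the acid at buffered pH without enolisation, and the alkene scavenger removes HOCl before it can chlorinate the anisole ring.

Step 8
Reactants: 14 (7-methoxy-4-oxo-2-phenyl-4H-chromen-8-yl)acetic acid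
Product: 15 methyl (7-methoxy-4-oxo-2-phenyl-4H-chromen-8-yl)acetate
Conditions: MeOH, H2SO4 (cat.), reflux, 4 h
Reagents that add atoms: methanol, CO
Why: Fischer esterification of an unhindered CH2CO2H group, driven by methanol as solvent, on an acid-stable flavone.

Step 9
Reactants: 16 methyl 2-hydroxy-2-methylpropanoate
Product: 17 methyl 2-[(tert-butyldimethylsilyl)oxy]-2-methylpropanoate
Conditions: TBSOTf (1.2 equiv), 2,6-lutidine (1.6 equiv), CH2Cl2, 0 °C to rt, 3 h
Reagents that add atoms: tert-butyldimethylsilyl trifluoromethanesulfonate, CC(C)(C)[Si](C)(C)OS(=O)(=O)C(F)(F)F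
Why: O-silylation with the silyl triflate, which is reactive enough for a tertiary alcohol where the silyl chloride is not, using a hindered base that does not attack the ester.

Step 10
Reactants: 17 methyl 2-[(tert-butyldimethylsilyl)oxy]-2-methylpropanoate
Product: 19 2-[(tert-butyldimethylsilyl)oxy]-2-methylpropanal, via aluminium hemiacetal 18 (not isolated)
Conditions: i-Bu2AlH (1.1 equiv), CH2Cl2, −78 °C, 1 h; MeOH quench at −78 °C, then aq. KNaC4H4O6 (potassium sodium tartrate), rt
Reagents that add atoms: none
Why: Partial ester reduction in which the hindered, α-oxygenated tetrahedral aluminium hemiacetal 18 persists at −78 °C and releases the aldehyde only on work-up, when no hydride is left.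

Step 11 (key step)
Reactants: 15 methyl (7-methoxy-4-oxo-2-phenyl-4H-chromen-8-yl)acetate; 19 2-[(tert-butyldimethylsilyl)oxy]-2-methylpropanal
Product: 21 methyl 4-[(tert-butyldimethylsilyl)oxy]-3-hydroxy-2-(7-methoxy-4-oxo-2-phenyl-4H-chromen-8-yl)-4-methylpentanoate (racemic syn/anti mixture), via lithium ester enolate 20 (not isolated)
Conditions: LiN(SiMe3)2 (1.1 equiv), THF, −78 °C, 45 min; then 19 (1.3 equiv), −78 °C, 2 h; AcOH/THF quench at −78 °C
Reagents that add atoms: none
Why: Intermolecular aldol addition in which the amide base removes only the benzylic ester α-proton (pKa about 22, far below flavone C3–H), the non-enolisable aldehyde 19 can act only as acceptor, the cold acidic quench blocks retro-aldol and silyl migration, and the two new stereocentres form unselectively because both are erased in step 13.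

Step 12
Reactants: 21 methyl 4-[(tert-butyldimethylsilyl)oxy]-3-hydroxy-2-(7-methoxy-4-oxo-2-phenyl-4H-chromen-8-yl)-4-methylpentanoate
Product: 23 8-(4-hydroxy-5,5-dimethyl-2-oxotetrahydrofuran-3-yl)-7-methoxy-2-phenyl-4H-chromen-4-one (racemic cis/trans mixture), via diol ester 22 (not isolated)
Conditions: 48% aq. HF, MeCN, 0 °C to rt, 6 h; crude, then p-TsOH·H2O (10 mol%), CH2Cl2, rt, 4 h
Reagents that add atoms: none
Why: Acidic fluoride desilylation followed by lactonisation (intramolecular transesterification), in which non-basic conditions avoid retro-aldol, the gem-dimethyl effect favours closure of the five-membered ring, and a silyl-migrated isomer of 21 would give the same diol 22.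

Step 13
Reactants: 23 8-(4-hydroxy-5,5-dimethyl-2-oxotetrahydrofuran-3-yl)-7-methoxy-2-phenyl-4H-chromen-4-one
Product: 25 8-(5,5-dimethyl-2-oxo-2,5-dihydrofuran-3-yl)-7-methoxy-2-phenyl-4H-chromen-4-one (target), via secondary mesylate 24 (not isolated)
Conditions: MsCl (1.5 equiv), Et3N (5 equiv), CH2Cl2, 0 °C to rt, 12 h
Reagents that add atoms: none
Why: Mesylation followed by E1cB β-elimination, in which the α-proton flanked by aryl and lactone C=O is removed by Et3N from either diastereomer, C5 is quaternary so only the C3=C4 alkene can form, and the ring enforces the required geometry.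

## Compound list
1 | 2,4-dihydroxyacetophenone | CC(=O)c1ccc(O)cc1O | starting material
2 | allyl bromide | C=CCBr | starting material
3 | 1-[4-(allyloxy)-2-hydroxyphenyl]ethanone | CC(=O)c1ccc(OCC=C)cc1O | intermediate
4 | benzoyl chloride | O=C(Cl)c1ccccc1 | starting material
5 | dilithium phenoxide-enolate of 3 (not isolated) | [Li+].[Li+].C=C([O-])c1ccc(OCC=C)cc1[O-] | intermediate
6 | 1-[4-(allyloxy)-2-hydroxyphenyl]-3-phenylpropane-1,3-dione | O=C(CC(=O)c1ccccc1)c1ccc(OCC=C)cc1O | intermediate
7 | 7-(allyloxy)-2-hydroxy-2-phenylchroman-4-one, racemic cyclic hemiketal (not isolated) | O=C1CC(O)(c2ccccc2)Oc2cc(OCC=C)ccc21 | intermediate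
8 | 7-(allyloxy)-2-phenyl-4H-chromen-4-one | C=CCOc1ccc2c(=O)cc(-c3ccccc3)oc2c1 | intermediate
9 | 8-allyl-2-phenyl-8H-chromene-4,7-dione, racemic ortho-dienone (not isolated) | C=CCC1C(=O)C=CC2=C1OC(c1ccccc1)=CC2=O | intermediate
10 | 8-allyl-7-hydroxy-2-phenyl-4H-chromen-4-one | C=CCc1c(O)ccc2c(=O)cc(-c3ccccc3)oc12 | intermediate
11 | 8-allyl-7-methoxy-2-phenyl-4H-chromen-4-one | C=CCc1c(OC)ccc2c(=O)cc(-c3ccccc3)oc12 | intermediate
12 | 8-(2,3-dihydroxypropyl)-7-methoxy-2-phenyl-4H-chromen-4-one, racemic (not isolated) | OCC(O)Cc1c(OC)ccc2c(=O)cc(-c3ccccc3)oc12 | intermediate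
13 | (7-methoxy-4-oxo-2-phenyl-4H-chromen-8-yl)acetaldehyde | O=CCc1c(OC)ccc2c(=O)cc(-c3ccccc3)oc12 | intermediate
14 | (7-methoxy-4-oxo-2-phenyl-4H-chromen-8-yl)acetic acid | OC(=O)Cc1c(OC)ccc2c(=O)cc(-c3ccccc3)oc12 | intermediate
15 | methyl (7-methoxy-4-oxo-2-phenyl-4H-chromen-8-yl)acetate | COC(=O)Cc1c(OC)ccc2c(=O)cc(-c3ccccc3)oc12 | intermediate
16 | methyl 2-hydroxy-2-methylpropanoate | COC(=O)C(C)(C)O | starting material
17 | methyl 2-[(tert-butyldimethylsilyl)oxy]-2-methylpropanoate | COC(=O)C(C)(C)O[Si](C)(C)C(C)(C)C | intermediate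
18 | diisobutylaluminium hemiacetal alkoxide of 17, racemic (not isolated) | COC(O[Al](CC(C)C)CC(C)C)C(C)(C)O[Si](C)(C)C(C)(C)C | intermediate
19 | 2-[(tert-butyldimethylsilyl)oxy]-2-methylpropanal | O=CC(C)(C)O[Si](C)(C)C(C)(C)C | intermediate
20 | lithium enolate of 15 (not isolated) | [Li+].COC([O-])=Cc1c(OC)ccc2c(=O)cc(-c3ccccc3)oc12 | intermediate
21 | methyl 4-[(tert-butyldimethylsilyl)oxy]-3-hydroxy-2-(7-methoxy-4-oxo-2-phenyl-4H-chromen-8-yl)-4-methylpentanoate, racemic syn/anti mixture | COC(=O)C(C(O)C(C)(C)O[Si](C)(C)C(C)(C)C)c1c(OC)ccc2c(=O)cc(-c3ccccc3)oc12 | intermediate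
22 | methyl 3,4-dihydroxy-2-(7-methoxy-4-oxo-2-phenyl-4H-chromen-8-yl)-4-methylpentanoate, racemic syn/anti mixture (not isolated) | COC(=O)C(C(O)C(C)(C)O)c1c(OC)ccc2c(=O)cc(-c3ccccc3)oc12 | intermediate
23 | 8-(4-hydroxy-5,5-dimethyl-2-oxotetrahydrofuran-3-yl)-7-methoxy-2-phenyl-4H-chromen-4-one, racemic cis/trans mixture | COc1ccc2c(=O)cc(-c3ccccc3)oc2c1C1C(O)C(C)(C)OC1=O | intermediate
24 | 4-(7-methoxy-4-oxo-2-phenyl-4H-chromen-8-yl)-2,2-dimethyl-5-oxotetrahydrofuran-3-yl methanesulfonate, racemic cis/trans mixture (not isolated) | COc1ccc2c(=O)cc(-c3ccccc3)oc2c1C1C(OS(C)(=O)=O)C(C)(C)OC1=O | intermediate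
25 | 8-(5,5-dimethyl-2-oxo-2,5-dihydrofuran-3-yl)-7-methoxy-2-phenyl-4H-chromen-4-one (achiral) | COc1ccc2c(=O)cc(-c3ccccc3)oc2c1C1=CC(C)(C)OC1=O | target

## Step count and risks
Total step count: 13.
Longest linear sequence: 11 steps (1 → 25 through steps 1–8 and 11–13). The side branch 16 → 19 is 2 steps.

**Step 11 (most at risk).** A di-ortho-substituted arylacetate enolate meets an α-quaternary aldehyde, so conversion may be low or retro-aldol may intervene. The fallback sets out from acid 14 and comes back at target 25.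
- Acid 14 is esterified (DCC, DMAP, CH2Cl2) with commercial 2-methylbut-3-en-2-ol to give 2-methylbut-3-en-2-yl (7-methoxy-4-oxo-2-phenyl-4H-chromen-8-yl)acetate F1.
- The vinyl group of F1 is cleaved (OsO4 cat., NaIO4, 2,6-lutidine, dioxane/H2O) to 2-methyl-1-oxopropan-2-yl (7-methoxy-4-oxo-2-phenyl-4H-chromen-8-yl)acetate F2.
- DBU in MeCN at rt then closes the five-membered ring by intramolecular aldol condensation, where proximity replaces the difficult bimolecular encounter.
- This gives 25 directly. Any hydroxylactone 23 that survives is put through step 13.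

**Step 4.** Some 6-allyl isomer or thermal decomposition at 215 °C is possible. The fallback sets out from 3 and comes back at 11, moving the rearrangement ahead of flavone formation.
- Ether 3 is heated in N,N-diethylaniline, where migration goes to the position between the two oxygens, giving 1-(3-allyl-2,4-dihydroxyphenyl)ethanone F3.
- One equivalent of MeI with K2CO3 in acetone methylates only the non-chelated 4-OH to give 1-(3-allyl-2-hydroxy-4-methoxyphenyl)ethanone F4.
- LiN(SiMe3)2 (3 equiv) and benzoyl chloride 4 give 1-(3-allyl-2-hydroxy-4-methoxyphenyl)-3-phenylpropane-1,3-dione F5.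
- Brief treatment with p-TsOH in warm toluene cyclodehydrates F5 to 11.

**Step 10.** Over-reduction to the alcohol or loss of the fairly volatile aldehyde is possible. The fallback sets out from 17 and comes back at 19.
- Ester 17 is reduced fully with LiAlH4 in Et2O at 0 °C to 2-[(tert-butyldimethylsilyl)oxy]-2-methylpropan-1-ol F6.
- F6 is purified and then oxidised with Dess-Martin periodinane in CH2Cl2 (or under Swern conditions) to 19.
- The redox level is then fixed by an oxidation that cannot overshoot on this α-quaternary substrate.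

## Further compounds
F1 | step 11 | 2-methylbut-3-en-2-yl (7-methoxy-4-oxo-2-phenyl-4H-chromen-8-yl)acetate | C=CC(C)(C)OC(=O)Cc1c(OC)ccc2c(=O)cc(-c3ccccc3)oc12
F2 | step 11 | 2-methyl-1-oxopropan-2-yl (7-methoxy-4-oxo-2-phenyl-4H-chromen-8-yl)acetate | O=CC(C)(C)OC(=O)Cc1c(OC)ccc2c(=O)cc(-c3ccccc3)oc12
F3 | step 4 | 1-(3-allyl-2,4-dihydroxyphenyl)ethanone | CC(=O)c1ccc(O)c(CC=C)c1O
F4 | step 4 | 1-(3-allyl-2-hydroxy-4-methoxyphenyl)ethanone | CC(=O)c1ccc(OC)c(CC=C)c1O
F5 | step 4 | 1-(3-allyl-2-hydroxy-4-methoxyphenyl)-3-phenylpropane-1,3-dione | O=C(CC(=O)c1ccccc1)c1ccc(OC)c(CC=C)c1O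
F6 | step 10 | 2-[(tert-butyldimethylsilyl)oxy]-2-methylpropan-1-ol | OCC(C)(C)O[Si](C)(C)C(C)(C)C
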